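Start by counting. Each triple product costs 3 reagent. In gamma the charged reagent could therefore carry 83.3 % of the substrate to triple product. Call that share, charged reagent over 3 times charged substrate, the reagent ceiling C. Exact stoichiometry, C = 100 %, is the zero of the scale. Below it reagent is the limiting reagent. Above it a surplus remains to attack triple product.

| setting | Tuesday's | Saturday's | delta | gamma | zeta | epsilon | eta |
|---|---|---|---|---|---|---|---|
| substrate | 0.40 M | 0.40 M | 0.40 M | 0.40 M | 0.40 M | 0.40 M | 0.40 M |
| reagent | 0.22 M | 2.3 M | 2.00 M | 1.00 M | 0.150 M | 0.800 M | 0.480 M |
| remark | run made earlier | run made earlier |  |  |  |  |  |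
| time |  |  | 2.5 min | 2.5 min | 2.5 min | 2.5 min | 2.5 min |

| run | time / s | triple product / % | substrate / % |
|---|---|---|---|
| Tuesday's | 20.0 | 1 | 41 |
| Tuesday's | 40.0 | 1 | 31 |
| Tuesday's | 60.0 | 2 | 23 |
| Tuesday's | 80.0 | 3 | 22 |
| Saturday's | 10.0 | 74 | 0 |
| Saturday's | 15.0 | 78 | 0 |
| Saturday's | 30.0 | 66 | 0 |
| Saturday's | 80.0 | 32 | 0 |

(standard deviation of a reading: 1.5 percentage points)

- percentages count the substrate that a species holds: one side product B counts as two
- the earlier runs were read with a standard deviation of 1.5 percentage points
- steps under discussion: substrate + reagent -> mono adduct + released group; reagent + mono adduct -> double product + released group; reagent + double product -> triple product + released group; reagent + triple product -> tetra adduct + released group; substrate + released group -> side product A; substrate + mono adduct -> side product B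

* all flasks from highest to lowest amount of triple product, in percent of the substrate charged, at 2.5 min (delta / gamma / zeta / epsilon / eta)
* the same order at 30 s (delta / gamma / zeta / epsilon / eta)
* the amount of triple product, in percent of the substrate charged of the flask you put first, at 2.5 min
* the amount of triple product, in percent of the substrate charged of the flask you put last, at 2.5 min

So rank by C? Epsilon has 66.7 %, eta 40.0 %, zeta 12.5 %, delta 167 %. But a ceiling is not a yield. Saturday's flask has C = 192 %, and its highest reading of triple product is still 78 %. Use that reading as a factor on gamma's ceiling and you get 65.0 %.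

That discount may be too kind to lean flasks. Tuesday's C is 18.3 %, yet it reads 3 % at 80.0 s, give or take 1.5 percentage points. The ratio of that reading to the ceiling is 0.164, less than Saturday's factor, so short reagent costs more. Zeta's ceiling lies lower still, and Tuesday's ratio gives zeta about 2.05 %.

Delta has the opposite doubt. Its surplus is 0.800 M, Saturday's 1.10 M. Saturday's triple product reads 66 % at 30.0 s and 32 % at 80.0 s, and those two readings give a half-life of about 47.9 s. Treat the fall as pseudo-first-order, its rate constant in proportion to the surplus, and delta's half-life is about 65.8 s. From a peak like Saturday's, delta keeps about 18.8 % at 2.5 min. Eta's ceiling with Tuesday's ratio and Saturday's factor gives 6.55 % to 31.2 %, a range with delta's figure inside it. My order is gamma, epsilon, delta, eta, zeta, and delta before eta is a doubtful placing. At 30 s, which is shorter than delta's half-life, I put delta first.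

The forecast says gamma > epsilon > delta > eta > zeta at 2.5 min and delta > gamma > epsilon > eta > zeta at 30 s. It gives 65 % (55 % to 74 %) for the first flask and 1 % (0.2 % to 3 %) for the last, a lower figure than my 2.05 % for zeta. Its grounds: "Gamma (2.5 eq) nearly stalls at triple product once reagent runs out".

Both orders come out as the forecast has them: gamma > epsilon > delta > eta > zeta, then delta > gamma > epsilon > eta > zeta.

    substrate + reagent → mono adduct + released group (k = 0.470 L mol⁻¹ s⁻¹)
    reagent + mono adduct → double product + released group (k = 0.230 L mol⁻¹ s⁻¹)
    reagent + double product → triple product + released group (k = 0.390 L mol⁻¹ s⁻¹)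
    reagent + triple product → tetra adduct + released group (k = 0.0150 L mol⁻¹ s⁻¹)
    substrate + released group → side product A (k = 0.00260 L mol⁻¹ s⁻¹)
    substrate + mono adduct → side product B (k = 0.130 L mol⁻¹ s⁻¹)

At 2.5 min gamma gives 64.3 % and zeta 0.391 %. In gamma 0.25 % of the reagent is left at 2.50 min, and triple product stands at 64.5 % at 25.0 min. Gamma's result is 77.2 % of its ceiling of 83.3 %, while zeta's is 3.13 % of its ceiling. The neighbour of zeta charged with 0.16 M of substrate has its ceiling raised to 31.2 %, and it holds 6.60 % of triple product at 2.50 min.

Readings and results were computed for substances that don't exist; the scatter is artificial.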